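**Plan**

- Retrosynthesis: the butenolide is detached at C12–C13 and C12 at C11–C12. The C17 formyl group is led back to an 8(17)-exo-methylene. The trans-decalin is opened at C9–C10 and C4–C5 to an acyclic (E,E)-epoxy diene, whose C3=C4 bond goes back to an aldehyde and a malonate.
- Forward: farnesol (C1–C3, C5–C11, C17, C20) is shortened to a C12 aldehyde, diethyl malonate adds C4, C18 and C19, and the oxirane is installed. Rings A and B then close in one operation (C4–C5 first, C9–C10 second). C3 is deoxygenated, C17 hydroxylated, the side chain grown at C11 (C12 by methylenation, C13–C16 by B-alkyl Suzuki coupling), and C17 oxidized last.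
- Enabling feature: C4 of ring A is quaternary, carries the two CH2OH arms (C18, C19) and sits next to the ring-fusion carbon C5. A tertiary C4 radical set free from a 2,2-bis(silyloxymethyl)oxirane can therefore open a chair–chair closure of rings A and B.
- Stereochemistry: a Sharpless epoxidation fixes the oxirane CH (C3, R). This centre relays to C5, C10 and C9 in the bicyclization and is then removed. C8 is set at the end by equilibration of the C17 aldehyde to the equatorial position.

Key step: step 11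

Remarks: labdane numbering is used for the bicyclic compounds (C11 on C9, C17 on C8, C18/C19 on C4, C20 on C10). All of them belong to the ent series, and α means the face of the C20 methyl. PMB = 4-methoxybenzyl, TBS = tert-butyldimethylsilyl, TES = triethylsilyl.
Assumption on the chemistry: the lipase of step 6 acylates the hydroxymethyl arm trans to the chain, as with simpler 2-alkylidene-1,3-propanediols; if it took the other arm, the same sequence with L-(+)-tartrate in step 9 would lead to the same oxirane.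

**Route**

Step 1
Reactants: 1 (2E,6E)-farnesol
Product: 2 (2E,6E)-farnesyl 4-methoxybenzyl ether
Conditions: NaH, PMBCl, Bu4NI (cat.), THF/DMF, 0 °C → rt
Reagents that add atoms: 4-methoxybenzyl chloride, COc1ccc(CCl)cc1
Why: Williamson etherification of the primary allylic alkoxide; an ether is chosen in place of the usual farnesyl ester because it has to survive two DIBAL-H reductions and can later be removed oxidatively beside three silyl ethers.

Step 2
Reactants: 2 (2E,6E)-farnesyl 4-methoxybenzyl ether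
Product: 4 racemic 10,11-epoxyfarnesyl 4-methoxybenzyl ether, via bromohydrin 3 (not isolated)
Conditions: NBS, THF/H2O, 0 °C; then K2CO3, MeOH, rt
Reagents that add atoms: water, O (the oxirane oxygen); N-bromosuccinimide, O=C1CCC(=O)N1Br (bromine only in 3)
Why: Terminal-selective bromohydrin formation (in aqueous THF the coiled polyene exposes only the terminal trisubstituted alkene, and water opens the bromonium ion at the tertiary carbon) followed by intramolecular Williamson closure; the new stereocentre is racemic and is destroyed in step 3.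

Step 3
Reactants: 4 racemic 10,11-epoxyfarnesyl 4-methoxybenzyl ether
Product: 5 (4E,8E)-10-[(4-methoxybenzyl)oxy]-4,8-dimethyldeca-4,8-dienal
Conditions: HIO4·2H2O, THF/Et2O, 0 °C
Reagents that add atoms: none
Why: Periodic acid hydrolyses the oxirane to the glycol and cleaves it (Malaprade glycol cleavage) to the aldehyde and acetone, leaving the two trisubstituted alkenes and the PMB ether untouched.

Step 4
Reactants: 5 (4E,8E)-10-[(4-methoxybenzyl)oxy]-4,8-dimethyldeca-4,8-dienal; 6 diethyl malonate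
Product: 7 diethyl 2-[(4E,8E)-10-[(4-methoxybenzyl)oxy]-4,8-dimethyldeca-4,8-dien-1-ylidene]propanedioate
Conditions: piperidine (cat.), AcOH (cat.), toluene, Dean–Stark, reflux
Reagents that add atoms: none
Why: Knoevenagel condensation under piperidinium acetate catalysis with removal of water; the malonate carbon becomes C4 and its ester carbons C18 and C19, and with two identical ester groups the new alkene has no geometry to control.

Step 5
Reactants: 7 diethyl alkylidenemalonate
Product: 8 2-[(4E,8E)-10-[(4-methoxybenzyl)oxy]-4,8-dimethyldeca-4,8-dien-1-ylidene]propane-1,3-diol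
Conditions: DIBAL-H (5 equiv), CH2Cl2, −78 → 0 °C; Rochelle salt
Reagents that add atoms: none
Why: DIBAL-H reduces both ester groups of an alkylidene malonate by 1,2-addition to the 2-alkylidene-1,3-diol (ester reduction), and the PMB ether is inert where an ester on the farnesyl oxygen would be lost.

Step 6
Reactants: 8 2-alkylidenepropane-1,3-diol
Product: 9 (2E,6E,10E)-2-(hydroxymethyl)-12-[(4-methoxybenzyl)oxy]-6,10-dimethyldodeca-2,6,10-trien-1-yl acetate (acetoxymethyl arm trans to the chain)
Conditions: lipase PS (Burkholderia cepacia, immobilized), vinyl acetate, iPr2O, rt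
Reagents that add atoms: vinyl acetate, C=COC(C)=O
Why: Lipase-catalysed irreversible transesterification with an enol ester acylates 2-alkylidene-1,3-propanediols at the less hindered arm trans to the alkyl chain; this differentiates the two diastereotopic arms, which would otherwise steer a titanium–tartrate epoxidation to opposite faces.

Step 7
Reactants: 9 (2E)-monoacetate
Product: 10 (2Z,6E,10E)-2-{[(tert-butyldimethylsilyl)oxy]methyl}-12-[(4-methoxybenzyl)oxy]-6,10-dimethyldodeca-2,6,10-trien-1-yl acetate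
Conditions: TBSCl, imidazole, DMF, 0 °C → rt
Reagents that add atoms: tert-butyldimethylsilyl chloride, CC(C)(C)[Si](C)(C)Cl
Why: Imidazole-promoted silylation of the remaining primary allylic alcohol (the arm cis to the chain) is fast enough to precede any acetyl migration between the arms.

Step 8
Reactants: 10 acetate silyl ether
Product: 11 (2Z,6E,10E)-2-{[(tert-butyldimethylsilyl)oxy]methyl}-12-[(4-methoxybenzyl)oxy]-6,10-dimethyldodeca-2,6,10-trien-1-ol (free hydroxymethyl trans to the chain)
Conditions: DIBAL-H (2.5 equiv), CH2Cl2, −78 °C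
Reagents that add atoms: none
Why: Reductive cleavage of the acetate at low temperature frees the trans arm without the basic alkoxide equilibration that could move the silyl group from one arm to the other.

Step 9
Reactants: 11 (2Z)-mono-TBS allylic alcohol
Product: 12 [(2S,3R)-2-{[(tert-butyldimethylsilyl)oxy]methyl}-3-{(3E,7E)-9-[(4-methoxybenzyl)oxy]-3,7-dimethylnona-3,7-dien-1-yl}oxiran-2-yl]methanol
Conditions: Ti(OiPr)4 (0.1 equiv), D-(−)-diisopropyl tartrate (0.12 equiv), t-BuOOH, 4 Å MS, CH2Cl2, −20 °C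
Reagents that add atoms: tert-butyl hydroperoxide, CC(C)(C)OO
Why: Katsuki–Sharpless asymmetric epoxidation, in which the only free allylic alcohol binds the titanium–tartrate–peroxide complex so that the other two alkenes are not touched; with the directing hydroxymethyl trans to the chain, D-(−)-tartrate delivers oxygen to the face that makes the oxirane CH carbon (future C3) R and C4 S.

Step 10
Reactants: 12 epoxy alcohol
Product: 13 (3R)-2,2-bis{[(tert-butyldimethylsilyl)oxy]methyl}-3-{(3E,7E)-9-[(4-methoxybenzyl)oxy]-3,7-dimethylnona-3,7-dien-1-yl}oxirane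
Conditions: TBSCl, imidazole, DMF, rt
Reagents that add atoms: tert-butyldimethylsilyl chloride, CC(C)(C)[Si](C)(C)Cl
Why: Silylation under weakly basic conditions caps the second arm without generating the free alkoxide that would start a Payne rearrangement of the 2,3-epoxy alcohol.

Step 11
Reactants: 13 bis(silyloxymethyl) epoxy diene
Product: 15 decalin alcohol 18,19-bis(TBS-oxy)-11-(PMB-oxy)-12,13,14,15,16-pentanor-ent-labd-8(17)-en-3α-ol (3α-OH equatorial; 5β-H; 9β-H; 10α-CH3), via C3 trimethylsilyl ether 14 (not isolated)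
Conditions: Cp2TiCl2 (0.2 equiv), Mn dust, TMSCl, 2,4,6-collidine, THF (degassed), rt; then K2CO3, MeOH, rt
Reagents that add atoms: chlorotrimethylsilane, C[Si](C)(C)Cl (silicon only in 14)
Why: Cp2TiCl, formed in the flask from Cp2TiCl2 and Mn, transfers one electron to the oxirane and cleaves the C4–O bond to the tertiary C4 radical flanked by the two silyloxymethyl arms; the cascade is ended by a second Ti(III), which removes a C17 hydrogen to leave the 8(17)-exo-methylene, and TMSCl/collidine releases the catalyst from the C3 alkoxide. The closest known reaction is the titanocene(III)-mediated radical bicyclization of 10,11-epoxyfarnesyl esters to 3-hydroxy exo-methylene trans-decalins, to which the ether terminus and the oxygenated arms are spectator changes. Ring A closes 6-endo-trig by forming C4–C5 and ring B closes 6-endo-trig by forming C9–C10. C5, C10 and C9 arise in one chair–chair arrangement in which the bulky C3–OTi group lies equatorial, so the (3R) centre fixes 5β-H and 10α-CH3, and the E geometry of both trisubstituted alkenes gives the trans ring fusion and the equatorial C9 arm. The step needs the C4 radical to add to the C5=C10 alkene faster than it is reduced by Ti(III), which the low stationary Ti(III) concentration of the catalytic protocol and the shielding of the fully substituted radical carbon should secure, and it needs exo-selective termination, which follows from hydrogen removal at the least hindered position, the C17 methyl.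

Step 12
Reactants: 15 decalin alcohol
Product: 16 thiocarbamate O-[18,19-bis(TBS-oxy)-11-(PMB-oxy)-12,13,14,15,16-pentanor-ent-labd-8(17)-en-3α-yl] 1H-imidazole-1-carbothioate
Conditions: 1,1'-thiocarbonyldiimidazole, DMAP (cat.), toluene, 90 °C
Reagents that add atoms: 1,1'-thiocarbonyldiimidazole, S=C(n1ccnc1)n1ccnc1
Why: Thioacylation of the hindered equatorial C3 alcohol (first half of a Barton–McCombie deoxygenation) runs without strong base and so avoids an alkoxide that could take over a silyl group from the C4 arms.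

Step 13
Reactants: 16 thiocarbamate
Product: 17 alkene 18,19-bis(TBS-oxy)-11-(PMB-oxy)-12,13,14,15,16-pentanor-ent-labd-8(17)-ene
Conditions: Bu3SnH, AIBN (cat.), toluene, 110 °C
Reagents that add atoms: none
Why: Barton–McCombie radical deoxygenation, in which the stannyl radical adds to sulfur, β-scission releases the secondary C3 radical and Bu3SnH quenches it; the only stereocentre lost is C3, which has done its work.

Step 14
Reactants: 17 alkene
Product: 19 primary alcohol 18,19-bis(TBS-oxy)-11-(PMB-oxy)-12,13,14,15,16-pentanor-ent-labdan-17-ol (8β-H; C17 α and axial), via C17 alkylborane 18 (not isolated)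
Conditions: BH3·THF, THF, 0 °C → rt; then NaOH, H2O2, 0 °C → rt
Reagents that add atoms: hydrogen peroxide, OO (the C17 oxygen); borane, B (boron only in 18)
Why: Anti-Markovnikov hydroboration–oxidation, in which borane approaches the exo-methylene from the β face, away from the syn-axial C20 methyl, so that hydrogen enters at C8β and C17 becomes axial; this C8 configuration is corrected in step 21.

Step 15
Reactants: 19 primary alcohol
Product: 20 silyl ether 18,19-bis(TBS-oxy)-17-(TES-oxy)-11-(PMB-oxy)-12,13,14,15,16-pentanor-ent-labdane (8β-H)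
Conditions: TESCl, imidazole, DMF, rt
Reagents that add atoms: chlorotriethylsilane, CC[Si](Cl)(CC)CC
Why: Silylation gives a triethylsilyl ether that survives the next four steps and can be removed later beside the two neopentyl TBS ethers.

Step 16
Reactants: 20 silyl ether
Product: 21 alcohol 18,19-bis(TBS-oxy)-17-(TES-oxy)-12,13,14,15,16-pentanor-ent-labdan-11-ol (8β-H)
Conditions: DDQ, CH2Cl2/pH 7 buffer, 0 °C
Reagents that add atoms: none
Why: Oxidative PMB ether cleavage by DDQ through the benzylic oxocarbenium ion and its hydrolysis, under buffered two-phase conditions in which the three silyl ethers are stable.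

Step 17
Reactants: 21 alcohol
Product: 22 aldehyde 18,19-bis(TBS-oxy)-17-(TES-oxy)-12,13,14,15,16-pentanor-ent-labdan-11-al (8β-H)
Conditions: Dess–Martin periodinane, CH2Cl2, 0 °C → rt
Reagents that add atoms: none
Why: Dess–Martin oxidation of the primary alcohol stops at the aldehyde and is free of base, so the C9 centre next to the new carbonyl is not enolized.

Step 18
Reactants: 22 aldehyde
Product: 23 vinyl compound 18,19-bis(TBS-oxy)-17-(TES-oxy)-13,14,15,16-tetranor-ent-labd-11-ene (8β-H)
Conditions: Ph3PCH3Br, KHMDS, THF, −78 → 0 °C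
Reagents that add atoms: methyltriphenylphosphonium bromide, C[P+](c1ccccc1)(c1ccccc1)c1ccccc1.[Br-]
Why: Wittig methylenation adds C12; the small salt-free ylide should add to the hindered aldehyde at low temperature faster than it deprotonates C9, so C9 keeps its configuration.

Step 19
Reactants: 23 vinyl compound; 24 3-bromofuran-2(5H)-one
Product: 26 butenolide 18,19-bis(TBS-oxy)-17-(TES-oxy)-ent-labd-13-en-16,15-olide (8β-H), via C12 alkyl-9-BBN 25 (not isolated)
Conditions: 9-BBN, THF, rt; then 24, Pd(dppf)Cl2 (cat.), AsPh3 (cat.), aq. K3PO4, DMF, rt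
Reagents that add atoms: 9-borabicyclo[3.3.1]nonane, B1C2CCCC1CCC2 (boron only in 25)
Why: 9-BBN hydroborates the monosubstituted alkene with boron at C12, and B-alkyl Suzuki–Miyaura coupling with the α-bromobutenolide forms C12–C13, installing the α-substituted butenolide with its C13=C14 double bond in place and the carbonyl at C16.

Step 20
Reactants: 26 butenolide
Product: 27 alcohol 18,19-bis(TBS-oxy)-17-hydroxy-ent-labd-13-en-16,15-olide (8β-H)
Conditions: PPTS (cat.), MeOH/CH2Cl2, 0 °C
Reagents that add atoms: none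
Why: Acid-catalysed methanolysis cleaves the triethylsilyl ether much faster than the two neopentyl primary TBS ethers and does not affect the butenolide.

Step 21
Reactants: 27 alcohol
Product: 29 aldehyde 18,19-bis(TBS-oxy)-17-oxo-ent-labd-13-en-16,15-olide (8α-H; formyl β and equatorial), via axial C17 aldehyde 28 (not isolated)
Conditions: Dess–Martin periodinane, CH2Cl2, rt; aq. Na2S2O3/NaHCO3 wash; then DBU (0.3 equiv), CH2Cl2, rt
Reagents that add atoms: none
Why: Dess–Martin oxidation gives the axial aldehyde, and base-mediated epimerization through the enolate moves the formyl group to the equatorial position, free of the 1,3-diaxial contact with the C20 methyl and trans to the C9 side chain; this thermodynamic C8 configuration is that of the target.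

Step 22
Reactants: 29 aldehyde
Product: 30 target, (1R,2S,4aS,8aS)-5,5-bis(hydroxymethyl)-8a-methyl-1-[2-(2-oxo-2,5-dihydrofuran-3-yl)ethyl]decahydronaphthalene-2-carbaldehyde
Conditions: HF·pyridine, THF/pyridine, 0 °C → rt
Reagents that add atoms: none
Why: Fluoride-mediated desilylation in a buffered, non-basic medium removes both TBS ethers without epimerizing the aldehyde or isomerizing the butenolide.

**Compound list**

1 | (2E,6E)-farnesol | CC(C)=CCC/C(C)=C/CC/C(C)=C/CO | starting material
2 | (2E,6E)-farnesyl 4-methoxybenzyl ether | CC(C)=CCC/C(C)=C/CC/C(C)=C/COCc1ccc(OC)cc1 | intermediate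
3 | (6E,10E)-3-bromo-12-[(4-methoxybenzyl)oxy]-2,6,10-trimethyldodeca-6,10-dien-2-ol, racemic (not isolated) | CC(C)(O)C(Br)CC/C(C)=C/CC/C(C)=C/COCc1ccc(OC)cc1 | intermediate
4 | 2,2-dimethyl-3-{(3E,7E)-9-[(4-methoxybenzyl)oxy]-3,7-dimethylnona-3,7-dien-1-yl}oxirane, racemic | CC1(C)OC1CC/C(C)=C/CC/C(C)=C/COCc1ccc(OC)cc1 | intermediate
5 | (4E,8E)-10-[(4-methoxybenzyl)oxy]-4,8-dimethyldeca-4,8-dienal | O=CCC/C(C)=C/CC/C(C)=C/COCc1ccc(OC)cc1 | intermediate
6 | diethyl malonate | CCOC(=O)CC(=O)OCC | starting material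
7 | diethyl 2-[(4E,8E)-10-[(4-methoxybenzyl)oxy]-4,8-dimethyldeca-4,8-dien-1-ylidene]propanedioate | CCOC(=O)C(=CCC/C(C)=C/CC/C(C)=C/COCc1ccc(OC)cc1)C(=O)OCC | intermediate
8 | 2-[(4E,8E)-10-[(4-methoxybenzyl)oxy]-4,8-dimethyldeca-4,8-dien-1-ylidene]propane-1,3-diol | OCC(CO)=CCC/C(C)=C/CC/C(C)=C/COCc1ccc(OC)cc1 | intermediate
9 | (2E,6E,10E)-2-(hydroxymethyl)-12-[(4-methoxybenzyl)oxy]-6,10-dimethyldodeca-2,6,10-trien-1-yl acetate | CC(=O)OC/C(CO)=C/CC/C(C)=C/CC/C(C)=C/COCc1ccc(OC)cc1 | intermediate
10 | (2Z,6E,10E)-2-{[(tert-butyldimethylsilyl)oxy]methyl}-12-[(4-methoxybenzyl)oxy]-6,10-dimethyldodeca-2,6,10-trien-1-yl acetate | CC(=O)OC/C(CO[Si](C)(C)C(C)(C)C)=C/CC/C(C)=C/CC/C(C)=C/COCc1ccc(OC)cc1 | intermediate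
11 | (2Z,6E,10E)-2-{[(tert-butyldimethylsilyl)oxy]methyl}-12-[(4-methoxybenzyl)oxy]-6,10-dimethyldodeca-2,6,10-trien-1-ol | OC/C(CO[Si](C)(C)C(C)(C)C)=C/CC/C(C)=C/CC/C(C)=C/COCc1ccc(OC)cc1 | intermediate
12 | [(2S,3R)-2-{[(tert-butyldimethylsilyl)oxy]methyl}-3-{(3E,7E)-9-[(4-methoxybenzyl)oxy]-3,7-dimethylnona-3,7-dien-1-yl}oxiran-2-yl]methanol | OC[C@@]1(CO[Si](C)(C)C(C)(C)C)O[C@@H]1CC/C(C)=C/CC/C(C)=C/COCc1ccc(OC)cc1 | intermediate
13 | (3R)-2,2-bis{[(tert-butyldimethylsilyl)oxy]methyl}-3-{(3E,7E)-9-[(4-methoxybenzyl)oxy]-3,7-dimethylnona-3,7-dien-1-yl}oxirane | CC(C)(C)[Si](C)(C)OCC1(CO[Si](C)(C)C(C)(C)C)O[C@@H]1CC/C(C)=C/CC/C(C)=C/COCc1ccc(OC)cc1 | intermediate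
14 | 3-O-trimethylsilyl ether of 15 (not isolated) | C[C@@]12CC[C@@H](O[Si](C)(C)C)C(CO[Si](C)(C)C(C)(C)C)(CO[Si](C)(C)C(C)(C)C)[C@H]1CCC(=C)[C@H]2COCc1ccc(OC)cc1 | intermediate
15 | 18,19-bis(TBS-oxy)-11-(PMB-oxy)-12,13,14,15,16-pentanor-ent-labd-8(17)-en-3α-ol | C[C@@]12CC[C@@H](O)C(CO[Si](C)(C)C(C)(C)C)(CO[Si](C)(C)C(C)(C)C)[C@H]1CCC(=C)[C@H]2COCc1ccc(OC)cc1 | intermediate
16 | O-[18,19-bis(TBS-oxy)-11-(PMB-oxy)-12,13,14,15,16-pentanor-ent-labd-8(17)-en-3α-yl] 1H-imidazole-1-carbothioate | C[C@@]12CC[C@@H](OC(=S)n3ccnc3)C(CO[Si](C)(C)C(C)(C)C)(CO[Si](C)(C)C(C)(C)C)[C@H]1CCC(=C)[C@H]2COCc1ccc(OC)cc1 | intermediate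
17 | 18,19-bis(TBS-oxy)-11-(PMB-oxy)-12,13,14,15,16-pentanor-ent-labd-8(17)-ene | C[C@@]12CCCC(CO[Si](C)(C)C(C)(C)C)(CO[Si](C)(C)C(C)(C)C)[C@H]1CCC(=C)[C@H]2COCc1ccc(OC)cc1 | intermediate
18 | 17-boranyl-18,19-bis(TBS-oxy)-11-(PMB-oxy)-12,13,14,15,16-pentanor-ent-labdane, 8β-H, written as the monoalkylborane (not isolated) | C[C@@]12CCCC(CO[Si](C)(C)C(C)(C)C)(CO[Si](C)(C)C(C)(C)C)[C@H]1CC[C@@H](CB)[C@H]2COCc1ccc(OC)cc1 | intermediate
19 | 18,19-bis(TBS-oxy)-11-(PMB-oxy)-12,13,14,15,16-pentanor-ent-labdan-17-ol, 8β-H | C[C@@]12CCCC(CO[Si](C)(C)C(C)(C)C)(CO[Si](C)(C)C(C)(C)C)[C@H]1CC[C@@H](CO)[C@H]2COCc1ccc(OC)cc1 | intermediate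
20 | 18,19-bis(TBS-oxy)-17-(TES-oxy)-11-(PMB-oxy)-12,13,14,15,16-pentanor-ent-labdane, 8β-H | C[C@@]12CCCC(CO[Si](C)(C)C(C)(C)C)(CO[Si](C)(C)C(C)(C)C)[C@H]1CC[C@@H](CO[Si](CC)(CC)CC)[C@H]2COCc1ccc(OC)cc1 | intermediate
21 | 18,19-bis(TBS-oxy)-17-(TES-oxy)-12,13,14,15,16-pentanor-ent-labdan-11-ol, 8β-H | C[C@@]12CCCC(CO[Si](C)(C)C(C)(C)C)(CO[Si](C)(C)C(C)(C)C)[C@H]1CC[C@@H](CO[Si](CC)(CC)CC)[C@H]2CO | intermediate
22 | 18,19-bis(TBS-oxy)-17-(TES-oxy)-12,13,14,15,16-pentanor-ent-labdan-11-al, 8β-H | C[C@@]12CCCC(CO[Si](C)(C)C(C)(C)C)(CO[Si](C)(C)C(C)(C)C)[C@H]1CC[C@@H](CO[Si](CC)(CC)CC)[C@H]2C=O | intermediate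
23 | 18,19-bis(TBS-oxy)-17-(TES-oxy)-13,14,15,16-tetranor-ent-labd-11-ene, 8β-H | C[C@@]12CCCC(CO[Si](C)(C)C(C)(C)C)(CO[Si](C)(C)C(C)(C)C)[C@H]1CC[C@@H](CO[Si](CC)(CC)CC)[C@H]2C=C | intermediate
24 | 3-bromofuran-2(5H)-one | BrC1=CCOC1=O | starting material
25 | 12-(9-borabicyclo[3.3.1]nonan-9-yl)-18,19-bis(TBS-oxy)-17-(TES-oxy)-13,14,15,16-tetranor-ent-labdane, 8β-H (not isolated) | C[C@@]12CCCC(CO[Si](C)(C)C(C)(C)C)(CO[Si](C)(C)C(C)(C)C)[C@H]1CC[C@@H](CO[Si](CC)(CC)CC)[C@H]2CCB1C2CCCC1CCC2 | intermediate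
26 | 18,19-bis(TBS-oxy)-17-(TES-oxy)-ent-labd-13-en-16,15-olide, 8β-H | C[C@@]12CCCC(CO[Si](C)(C)C(C)(C)C)(CO[Si](C)(C)C(C)(C)C)[C@H]1CC[C@@H](CO[Si](CC)(CC)CC)[C@H]2CCC1=CCOC1=O | intermediate
27 | 18,19-bis(TBS-oxy)-17-hydroxy-ent-labd-13-en-16,15-olide, 8β-H | C[C@@]12CCCC(CO[Si](C)(C)C(C)(C)C)(CO[Si](C)(C)C(C)(C)C)[C@H]1CC[C@@H](CO)[C@H]2CCC1=CCOC1=O | intermediate
28 | 18,19-bis(TBS-oxy)-17-oxo-ent-labd-13-en-16,15-olide, 8β-H, axial formyl (not isolated) | C[C@@]12CCCC(CO[Si](C)(C)C(C)(C)C)(CO[Si](C)(C)C(C)(C)C)[C@H]1CC[C@@H](C=O)[C@H]2CCC1=CCOC1=O | intermediate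
29 | 18,19-bis(TBS-oxy)-17-oxo-ent-labd-13-en-16,15-olide, 8α-H, equatorial formyl | C[C@@]12CCCC(CO[Si](C)(C)C(C)(C)C)(CO[Si](C)(C)C(C)(C)C)[C@H]1CC[C@H](C=O)[C@H]2CCC1=CCOC1=O | intermediate
30 | (1R,2S,4aS,8aS)-5,5-bis(hydroxymethyl)-8a-methyl-1-[2-(2-oxo-2,5-dihydrofuran-3-yl)ethyl]decahydronaphthalene-2-carbaldehyde (18,19-dihydroxy-17-oxo-ent-labd-13-en-16,15-olide, 8α-H) | C[C@@]12CCCC(CO)(CO)[C@H]1CC[C@H](C=O)[C@H]2CCC1=CCOC1=O | target

**Totals and risks**

Total step count: 22. Longest linear sequence: 22 steps, from 1 to 30; 6 and 24 are purchased and enter in steps 4 and 19.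

The three steps most likely to fail, riskiest first:

Step 11. The C4 radical carries two bulky, inductively withdrawing silyloxymethyl arms, so its attack on C5 may be slow. A second Ti(III) could then reduce it before the first ring closes, which would end in deoxygenation of the oxirane or in an uncyclized allylic alcohol. The fallback ties the two arms into one ring. It sets out from 12: the silyl group is removed with TBAF buffered by acetic acid to give the epoxy diol F1. Di-tert-butylsilyl bis(triflate) and 2,6-lutidine close the cyclic silylene F2, in which the radical carbon belongs to a six-membered dioxasilinane and is far less shielded. Stoichiometric Cp2TiCl (Cp2TiCl2, Mn, THF, aqueous work-up) should then give the silylene-bridged decalin alcohol F3. HF·pyridine frees the triol F4, and TBSCl/imidazole silylates its two primary hydroxyls in preference to the hindered secondary one, which brings the route back at 15.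

Step 19. The hindered alkylborane 25 may transmetalate slowly while the aqueous base degrades the bromobutenolide by ring opening and γ-deprotonation, so that protodeboronation takes over. The fallback builds the butenolide by enolate alkylation and sulfoxide elimination. It sets out from 23, which is hydroborated with 9-BBN and oxidized (NaOH, H2O2) to the C12 alcohol F5. I2, PPh3 and imidazole give the primary iodide F6. The lithium enolate of 3-(phenylsulfanyl)dihydrofuran-2(3H)-one (LDA, THF/DMPU) is alkylated to the α-alkyl-α-phenylsulfanyl lactone F7, a pair of C13 epimers. mCPBA at −78 °C gives the sulfoxides F8, whose thermal syn-elimination in toluene takes a ring hydrogen from C14 and leads back to the route at 26.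

Step 6. The lipase may not tell the two hydroxymethyl arms apart cleanly; every molecule acetylated on the other arm later ends as the enantiomeric oxirane, so the failure would show as erosion of enantiomeric purity. The fallback needs no arm selectivity. It sets out from 8, which is monosilylated statistically (NaH, 1 equiv TBSCl, THF) to a mixture of 11 and its geometric isomer, the (2E)-mono-TBS ether F9; the two are separated by chromatography. 11 goes on through steps 9 and 10. F9, whose free hydroxymethyl lies cis to the chain, is epoxidized with the mirror-image catalyst (Ti(OiPr)4, L-(+)-diisopropyl tartrate, t-BuOOH) to the epoxy alcohol F10, which has the same (3R) oxirane CH. Silylation of F10 (TBSCl, imidazole) brings both isomers back to the route at 13.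

**Further compounds**

F1 | step 11 | [(3R)-3-{(3E,7E)-9-[(4-methoxybenzyl)oxy]-3,7-dimethylnona-3,7-dien-1-yl}oxirane-2,2-diyl]dimethanol | OCC1(CO)O[C@@H]1CC/C(C)=C/CC/C(C)=C/COCc1ccc(OC)cc1
F2 | step 11 | (2R)-6,6-di-tert-butyl-2-{(3E,7E)-9-[(4-methoxybenzyl)oxy]-3,7-dimethylnona-3,7-dien-1-yl}-1,5,7-trioxa-6-silaspiro[2.5]octane | CC(C)(C)[Si]1(C(C)(C)C)OCC2(CO1)O[C@@H]2CC/C(C)=C/CC/C(C)=C/COCc1ccc(OC)cc1
F3 | step 11 | 18,19-[(di-tert-butylsilanediyl)bis(oxy)]-11-(PMB-oxy)-12,13,14,15,16-pentanor-ent-labd-8(17)-en-3α-ol | C[C@@]12CC[C@@H](O)C3(CO[Si](C(C)(C)C)(C(C)(C)C)OC3)[C@H]1CCC(=C)[C@H]2COCc1ccc(OC)cc1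
F4 | step 11 | 11-(PMB-oxy)-12,13,14,15,16-pentanor-ent-labd-8(17)-ene-3α,18,19-triol | C[C@@]12CC[C@@H](O)C(CO)(CO)[C@H]1CCC(=C)[C@H]2COCc1ccc(OC)cc1
F5 | step 19 | 18,19-bis(TBS-oxy)-17-(TES-oxy)-13,14,15,16-tetranor-ent-labdan-12-ol, 8β-H | C[C@@]12CCCC(CO[Si](C)(C)C(C)(C)C)(CO[Si](C)(C)C(C)(C)C)[C@H]1CC[C@@H](CO[Si](CC)(CC)CC)[C@H]2CCO
F6 | step 19 | 12-iodo-18,19-bis(TBS-oxy)-17-(TES-oxy)-13,14,15,16-tetranor-ent-labdane, 8β-H | C[C@@]12CCCC(CO[Si](C)(C)C(C)(C)C)(CO[Si](C)(C)C(C)(C)C)[C@H]1CC[C@@H](CO[Si](CC)(CC)CC)[C@H]2CCI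
F7 | step 19 | 13-(phenylsulfanyl)-18,19-bis(TBS-oxy)-17-(TES-oxy)-ent-labdan-16,15-olide, 8β-H, C13 epimers | C[C@@]12CCCC(CO[Si](C)(C)C(C)(C)C)(CO[Si](C)(C)C(C)(C)C)[C@H]1CC[C@@H](CO[Si](CC)(CC)CC)[C@H]2CCC1(Sc3ccccc3)CCOC1=O
F8 | step 19 | 13-(phenylsulfinyl)-18,19-bis(TBS-oxy)-17-(TES-oxy)-ent-labdan-16,15-olide, 8β-H, mixture of isomers | C[C@@]12CCCC(CO[Si](C)(C)C(C)(C)C)(CO[Si](C)(C)C(C)(C)C)[C@H]1CC[C@@H](CO[Si](CC)(CC)CC)[C@H]2CCC1(S(=O)c3ccccc3)CCOC1=O
F9 | step 6 | (2E,6E,10E)-2-{[(tert-butyldimethylsilyl)oxy]methyl}-12-[(4-methoxybenzyl)oxy]-6,10-dimethyldodeca-2,6,10-trien-1-ol | CC(C)(C)[Si](C)(C)OC/C(CO)=C/CC/C(C)=C/CC/C(C)=C/COCc1ccc(OC)cc1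
F10 | step 6 | [(2R,3R)-2-{[(tert-butyldimethylsilyl)oxy]methyl}-3-{(3E,7E)-9-[(4-methoxybenzyl)oxy]-3,7-dimethylnona-3,7-dien-1-yl}oxiran-2-yl]methanol | OC[C@]1(CO[Si](C)(C)C(C)(C)C)O[C@@H]1CC/C(C)=C/CC/C(C)=C/COCc1ccc(OC)cc1
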